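**Retrosynthetic overview**

- Numbering (terpenoid style): ring A = C1–C5 + C10 (C3 carries Br; C4 is quaternary with CH3 and the chain C12–C15); ring B = C5–C10 (C8 carries =CH2, C9 the CH2Ar group, C10 the angular CH3).
- Late disconnections: O–Si; C14–Br/C15–Cl (from a (14S)-epoxide through a bromonium ion); C3–Br (inversion of an axial C3–OH, itself made by reduction of a C3 ketone); C8=CH2 (from a C8 ketone); C12–C15 (prenyl Wittig on a C4 aldehyde, then diimide).
- Key disconnection: C3–C4 and C5–C10 in one operation. The enabling feature is the quaternary C4 next to the heteroatom-bearing C3 in ring A, read as a β-hydroxy aldehyde (C3–OH/C4–CHO, C12 at the aldehyde level), together with the angular C10–CH3, read as the H-atom adduct of a C10=CH2 alkene.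
- Ring order: an open-chain keto dialdehyde closes ring B first (C10 radical to C5 of an enal) and ring A second (C4 enolate to the C3 aldehyde). C9 is the only stereocentre bought (Evans auxiliary) and relays C5, C10 and C4 in the cascade; C3 is then fixed by substrate-controlled ketone reduction and inversion, and C14 by a catalyst-controlled epoxidation.

Key step: step 10

Remark: isomerically pure (2E)-geranic acid is assumed (the 2Z isomer would be deprotonated at C4 instead of at the C3 methyl group); in names, Ar = 3,5-dibromo-2-[tri(propan-2-yl)silyloxy]phenyl.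

**Route**

Step 1
Reactants: 1 2,4-dibromo-6-methylphenol
Product: 2 (2,4-dibromo-6-methylphenoxy)tri(propan-2-yl)silane
Conditions: TIPSOTf, 2,6-lutidine, CH2Cl2, 0 → 23 °C
Reagents that add atoms: triisopropylsilyl trifluoromethanesulfonate, CC(C)[Si](C(C)C)(C(C)C)OS(=O)(=O)C(F)(F)F
Why: O-silylation of the hindered phenol gives a base-stable, fluoride-labile aryl silyl ether that masks the acidic OH through all carbanion and radical steps.

Step 2
Reactants: 2 (2,4-dibromo-6-methylphenoxy)tri(propan-2-yl)silane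
Product: 3 [2,4-dibromo-6-(bromomethyl)phenoxy]tri(propan-2-yl)silane
Conditions: NBS, azobisisobutyronitrile (5 mol %), PhCF3, 85 °C
Reagents that add atoms: N-bromosuccinimide, O=C1CCC(=O)N1Br
Why: Wohl–Ziegler radical bromination takes place at the only benzylic C–H position, the electron-poor ring and the silyl ether being inert.

Step 3
Reactants: 4 5-bromo-2-methylpent-2-ene
Product: 5 (2E)-5-bromo-2-methylpent-2-enal
Conditions: SeO2, 1,4-dioxane, 80 °C
Reagents that add atoms: selenium dioxide, O=[Se]=O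
Why: SeO2 allylic oxidation of a 2-methylalk-2-ene (ene reaction, then [2,3]-shift) attacks the (E)-methyl group and gives the (E)-2-methylenal, the primary bromide being untouched.

Step 4
Reactants: 5 (2E)-5-bromo-2-methylpent-2-enal
Product: 6 (2E)-5-bromo-1,1-dimethoxy-2-methylpent-2-ene
Conditions: HC(OMe)3, MeOH, pyridinium p-toluenesulfonate (5 mol %), 23 °C
Reagents that add atoms: trimethyl orthoformate, COC(OC)OC
Why: acid-catalysed acetalisation with the orthoformate as water scavenger masks the enal so that a Grignard reagent can be made from the bromide.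

Step 5
Reactants: 7 (2E)-3,7-dimethylocta-2,6-dienoic acid (geranic acid); 8 (4S)-4-benzyl-1,3-oxazolidin-2-one
Product: 10 (4S)-4-benzyl-3-[(2E)-3,7-dimethylocta-2,6-dienoyl]-1,3-oxazolidin-2-one, via mixed pivalic anhydride 9 (not isolated)
Conditions: t-BuCOCl, Et3N, THF, −20 °C; then LiCl, 8, −20 → 23 °C
Reagents that add atoms: none
Why: N-acylation of the oxazolidinone through the mixed pivalic anhydride (LiCl/Et3N activation) installs the Evans auxiliary without touching the (E)-enoate geometry.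

Step 6
Reactants: 10 (4S)-4-benzyl-3-[(2E)-3,7-dimethylocta-2,6-dienoyl]-1,3-oxazolidin-2-one; 3 [2,4-dibromo-6-(bromomethyl)phenoxy]tri(propan-2-yl)silane
Product: 11 (4S)-4-benzyl-3-[(2S)-2-(ArCH2)-7-methyl-3-methylideneoct-6-enoyl]-1,3-oxazolidin-2-one
Conditions: NaN(SiMe3)2, THF, −78 °C; then 3, −78 → −40 °C
Reagents that add atoms: none
Why: Evans deconjugative alkylation, in which the base removes a proton from the C3 methyl group (cis to the carbonyl in the (E)-enoyl imide) and the chelated (Z)-dienolate is benzylated at the α-carbon on the face opposite the auxiliary benzyl group, which sets C9 (S at this stage) and leaves the C10=CH2 alkene.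

Step 7
Reactants: 11 (4S)-4-benzyl-3-[(2S)-2-(ArCH2)-7-methyl-3-methylideneoct-6-enoyl]-1,3-oxazolidin-2-one
Product: 12 (2S)-2-(ArCH2)-N-methoxy-N,7-dimethyl-3-methylideneoct-6-enamide
Conditions: MeNH(OMe)·HCl, AlMe3, CH2Cl2, −15 → 0 °C
Reagents that add atoms: N,O-dimethylhydroxylamine hydrochloride, CNOC.Cl
Why: aluminium amide transamination converts the acyl oxazolidinone into the Weinreb amide and frees the auxiliary without epimerisation of the α-stereocentre.

Step 8
Reactants: 12 (2S)-2-(ArCH2)-N-methoxy-N,7-dimethyl-3-methylideneoct-6-enamide; 6 (2E)-5-bromo-1,1-dimethoxy-2-methylpent-2-ene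
Product: 15 (2E,7S)-7-(ArCH2)-2,12-dimethyl-8-methylidene-6-oxotrideca-2,11-dienal, via Grignard reagent 13 (not isolated), via keto acetal 14 (not isolated)
Conditions: 6, Mg, THF, 23 °C; then 12, THF, −20 → 0 °C; then 1 M HCl, 0 °C
Reagents that add atoms: water, O
Why: Grignard addition to the Weinreb amide stops at the chelated tetrahedral intermediate and gives the ketone on work-up, and the dilute acid quench also hydrolyses the labile α,β-unsaturated dimethyl acetal to the (E)-enal.

Step 9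
Reactants: 15 (2E,7S)-7-(ArCH2)-2,12-dimethyl-8-methylidene-6-oxotrideca-2,11-dienal
Product: 17 (2E,7S)-7-(ArCH2)-2-methyl-8-methylidene-6-oxoundec-2-enedial, via epoxide 16 (not isolated)
Conditions: mCPBA (1.05 equiv), CH2Cl2, −20 °C; then H5IO6, THF/H2O, 0 °C
Reagents that add atoms: 3-chloroperoxybenzoic acid, O=C(OO)c1cccc(Cl)c1
Why: the peracid epoxidises the most electron-rich, trisubstituted isopropylidene alkene in preference to the hindered 1,1-disubstituted alkene and the electron-poor enal, and periodic acid cleaves the epoxide (through the diol) to the C3 aldehyde and acetone.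

Step 10
Reactants: 17 (2E,7S)-7-(ArCH2)-2-methyl-8-methylidene-6-oxoundec-2-enedial
Product: 20 (3R,4R,5S,9S,10R)-9-(ArCH2)-3-hydroxy-4,10-dimethyl-8-oxo-trans-decalin-4-carbaldehyde, via tertiary C10 radical 18 (not isolated), via ring-B enolate 19 (not isolated)
Conditions: Fe(acac)3 (30 mol %), PhSiH3 (2.5 equiv), HOCH2CH2OH (5 equiv), ClCH2CH2Cl/EtOH (5:1), 0.01 M, 0 → 23 °C
Reagents that add atoms: none
Why: Radical–polar crossover bicyclisation started by hydrogen-atom transfer: the iron hydride formed from Fe(acac)3 and PhSiH3 delivers H• to the CH2 terminus of the C10 alkene (this creates the C10 methyl group), the nucleophilic tertiary radical 18 adds to C5 of the (E)-2-methylenal (6-exo-trig, closes ring B), and the α-formyl radical is reduced to the iron enolate 19, which adds to the C3 aldehyde (6-(enolexo)-exo-trig aldol, closes ring A by the C3–C4 bond and fixes which of the two aldehydes is the donor). The closest known reaction type is the iron-hydride-initiated radical conjugate addition/intramolecular aldol polycyclisation of alkene–enal–aldehyde substrates to trans-decalins that carry a 3-hydroxy-4-methyl-4-formyl ring. Stereocontrol is relayed from C9: in the chair transition state of the radical addition the CH2Ar group on C9 and the enal on C5 are equatorial (C5 cis-1,3 to C9), and of the two arms on the planar C10 radical the longer 3-oxopropyl arm should take the pseudo-equatorial site and CH3 the axial one, which makes the ring fusion trans; this arm discrimination is the least secure element of the step. At C4 the enolate adds with the C5–H bond eclipsing the enolate C=C bond (minimal A(1,3) strain), so that the C(H)–O unit becomes equatorial and C4–CH3 axial, cis to the C10 methyl group, and the iron-bridged closed aldol transition state of the enolate whose oxygen is cis to the C4 methyl group (the geometry inherited from the s-trans enal) should place the new C3–OH equatorial, trans to the formyl group; the route does not rely on C3, because this centre passes through a ketone in steps 14 and 15. The step needs chemoselective H-atom transfer to the only electron-rich 1,1-disubstituted alkene (enal C=C, carbonyls and aryl bromides are poor acceptors) and cyclisation faster than reduction of the radical, which high dilution and the activated acceptor should secure; the C8 ketone cannot compete as aldol acceptor because that would require a strained bicyclo[2.2.1] ring.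

Step 11
Reactants: 20 (3R,4R,5S,9S,10R)-9-(ArCH2)-3-hydroxy-4,10-dimethyl-8-oxo-trans-decalin-4-carbaldehyde
Product: 21 (3R,4R,5S,9S,10R)-9-(ArCH2)-3-hydroxy-4,10-dimethyl-4-(4-methylpenta-1,3-dienyl)-trans-decalin-8-one
Conditions: (3-methylbut-2-en-1-yl)triphenylphosphonium bromide (3 equiv), NaN(SiMe3)2 (2.9 equiv), THF, 0 °C; then 20, −78 → 0 °C
Reagents that add atoms: (3-methylbut-2-en-1-yl)triphenylphosphonium bromide, CC(C)=CC[P+](c1ccccc1)(c1ccccc1)c1ccccc1.[Br-]
Why: Wittig olefination of the neopentylic aldehyde with the semi-stabilised allylic ylide, which is not basic enough to trigger retro-aldol of the free β-hydroxy aldehyde and reacts far faster with the aldehyde than with the hindered C8 ketone, adds C13–C15 (the E/Z mixture at C12=C13 is inconsequential).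

Step 12
Reactants: 21 (3R,4R,5S,9S,10R)-9-(ArCH2)-3-hydroxy-4,10-dimethyl-4-(4-methylpenta-1,3-dienyl)-trans-decalin-8-one
Product: 22 (3R,4R,5S,9S,10R)-9-(ArCH2)-3-hydroxy-4,10-dimethyl-4-(4-methylpent-3-enyl)-trans-decalin-8-one
Conditions: KO2C–N=N–CO2K (10 equiv), AcOH (20 equiv), pyridine/MeOH, 23 °C
Reagents that add atoms: none
Why: diimide, generated from dipotassium azodicarboxylate and acetic acid, transfers H2 in a concerted syn fashion to the 1,2-disubstituted C12=C13 alkene much faster than to the trisubstituted C14=C15 alkene and leaves aryl bromides and the ketone alone.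

Step 13
Reactants: 22 (3R,4R,5S,9S,10R)-9-(ArCH2)-3-hydroxy-4,10-dimethyl-4-(4-methylpent-3-enyl)-trans-decalin-8-one
Product: 23 (3R,4R,5S,9R,10S)-9-(ArCH2)-4,10-dimethyl-8-methylidene-4-(4-methylpent-3-enyl)-trans-decalin-3-ol
Conditions: methyltriphenylphosphonium bromide (5 equiv), KN(SiMe3)2 (4.8 equiv), THF, 0 °C; then 22, 0 → 50 °C
Reagents that add atoms: methyltriphenylphosphonium bromide, C[P+](c1ccccc1)(c1ccccc1)c1ccccc1.[Br-]
Why: Wittig methylenation of the C8 ketone with excess Ph3P=CH2, in which the C3 hydroxyl is carried as its alkoxide (no carbonyl is left β to it, so retro-aldol is excluded), the aryl silyl ether is inert and C9 stays in its thermodynamically preferred equatorial configuration.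

Step 14
Reactants: 23 (3R,4R,5S,9R,10S)-9-(ArCH2)-4,10-dimethyl-8-methylidene-4-(4-methylpent-3-enyl)-trans-decalin-3-ol
Product: 24 (4R,5S,9R,10S)-9-(ArCH2)-4,10-dimethyl-8-methylidene-4-(4-methylpent-3-enyl)-trans-decalin-3-one
Conditions: Dess–Martin periodinane (1.5 equiv), CH2Cl2, 0 → 23 °C
Reagents that add atoms: none
Why: Dess–Martin oxidation of the hindered secondary alcohol leaves both alkenes and the aryl silyl ether untouched and erases the C3 configuration of the aldol step, so that either C3 epimer converges on ketone 24.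

Step 15
Reactants: 24 (4R,5S,9R,10S)-9-(ArCH2)-4,10-dimethyl-8-methylidene-4-(4-methylpent-3-enyl)-trans-decalin-3-one
Product: 25 (3S,4R,5S,9R,10S)-9-(ArCH2)-4,10-dimethyl-8-methylidene-4-(4-methylpent-3-enyl)-trans-decalin-3-ol
Conditions: LiBH(s-Bu)3 (L-Selectride, 1.5 equiv), THF, −78 °C; then H2O, −78 → 0 °C
Reagents that add atoms: none
Why: the bulky tri-sec-butylborohydride approaches the C3 carbonyl along the equatorial trajectory, because the axial trajectory is blocked by the syn-axial hydrogens on C1 and C5, and gives the axial (3S) alcohol, trans to the axial C4 and C10 methyl groups, as is known for 4,4-disubstituted 3-ketones of trans-decalins (substrate-controlled reduction).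

Step 16
Reactants: 25 (3S,4R,5S,9R,10S)-9-(ArCH2)-4,10-dimethyl-8-methylidene-4-(4-methylpent-3-enyl)-trans-decalin-3-ol
Product: 26 (3R,4R,5S,9R,10S)-9-(ArCH2)-3-bromo-4,10-dimethyl-8-methylidene-4-(4-methylpent-3-enyl)-trans-decalin
Conditions: PPh3 (3 equiv), CBr4 (3 equiv), CH2Cl2, 0 → 23 °C
Reagents that add atoms: carbon tetrabromide, BrC(Br)(Br)Br
Why: Appel reaction, in which the axial C3 alcohol is converted into its alkoxyphosphonium ion and displaced by bromide with inversion (SN2) to give the equatorial C3 bromide of the target, both alkenes and the aryl silyl ether being inert to PPh3/CBr4.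

Step 17
Reactants: 26 (3R,4R,5S,9R,10S)-9-(ArCH2)-3-bromo-4,10-dimethyl-8-methylidene-4-(4-methylpent-3-enyl)-trans-decalin
Product: 27 (3R,4R,5S,9R,10S)-9-(ArCH2)-3-bromo-4-{2-[(2S)-3,3-dimethyloxiran-2-yl]ethyl}-4,10-dimethyl-8-methylidene-trans-decalin
Conditions: 1,2:4,5-di-O-isopropylidene-β-L-erythro-2,3-hexodiulo-2,6-pyranose (L-fructose-derived Shi ketone, 30 mol %), Oxone (2KHSO5·KHSO4·K2SO4, 1.4 equiv of KHSO5), K2CO3, Bu4NHSO4, MeCN/(MeO)2CH2/aq. Na2B4O7 buffer, 0 °C
Reagents that add atoms: potassium peroxymonosulfate, [K+].[O-]S(=O)(=O)OO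
Why: Shi asymmetric epoxidation with the L-fructose-derived ketone (dioxirane, spiro transition state) is expected to deliver the (14S)-epoxide by catalyst control, and the electron-rich trisubstituted alkene reacts with the electrophilic dioxirane much faster than the hindered 1,1-disubstituted exocyclic alkene.

Step 18
Reactants: 27 (3R,4R,5S,9R,10S)-9-(ArCH2)-3-bromo-4-{2-[(2S)-3,3-dimethyloxiran-2-yl]ethyl}-4,10-dimethyl-8-methylidene-trans-decalin
Product: 28 (3R,4R,5S,9R,10S)-9-(ArCH2)-3-bromo-4-[(3R)-3-bromo-4-hydroxy-4-methylpentyl]-4,10-dimethyl-8-methylidene-trans-decalin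
Conditions: Li2NiBr4 (0.4 M in THF, 2 equiv), THF, 0 → 23 °C; aqueous phosphate buffer
Reagents that add atoms: dilithium tetrabromonickelate, [Li+].[Li+].Br[Ni-2](Br)(Br)Br
Why: the soft, non-acidic bromide donor Li2NiBr4 opens the trisubstituted epoxide by SN2 attack at the less substituted C14 with inversion, giving the (14R)-bromide with a tertiary C15 alcohol (any regioisomer from attack at C15 would lead to the same bromonium ion in step 19).

Step 19
Reactants: 28 (3R,4R,5S,9R,10S)-9-(ArCH2)-3-bromo-4-[(3R)-3-bromo-4-hydroxy-4-methylpentyl]-4,10-dimethyl-8-methylidene-trans-decalin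
Product: 29 (3R,4R,5S,9R,10S)-9-(ArCH2)-3-bromo-4-[(3R)-3-bromo-4-chloro-4-methylpentyl]-4,10-dimethyl-8-methylidene-trans-decalin
Conditions: SOCl2 (1.5 equiv), 2,6-lutidine (2.5 equiv), CH2Cl2, −40 → 0 °C
Reagents that add atoms: thionyl chloride, O=S(Cl)Cl
Why: the tertiary chlorosulfite ionises with anchimeric assistance by the neighbouring bromine and the configurationally defined bromonium ion is opened by chloride at the tertiary carbon (Markovnikov), so that C14 keeps its configuration, while 2,6-lutidine traps HCl and protects the exocyclic alkene.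

Step 20
Reactants: 29 (3R,4R,5S,9R,10S)-9-(ArCH2)-3-bromo-4-[(3R)-3-bromo-4-chloro-4-methylpentyl]-4,10-dimethyl-8-methylidene-trans-decalin
Product: 30 2,4-dibromo-6-{[(3R,4R,5S,9R,10S)-3-bromo-4-[(3R)-3-bromo-4-chloro-4-methylpentyl]-4,10-dimethyl-8-methylidene-trans-decalin-9-yl]methyl}phenol (CNP0318265.2)
Conditions: Bu4NF (1.2 equiv), AcOH (1.5 equiv), THF, 0 °C
Reagents that add atoms: none
Why: fluoride cleaves the aryl silyl ether under acetic acid buffering (the electron-poor phenoxide is a good leaving group), conditions too mild to eliminate the alkyl halides or to cyclise the phenol onto the alkene.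

**Compound list**

1 | 2,4-dibromo-6-methylphenol | Cc1cc(Br)cc(Br)c1O | starting material
2 | (2,4-dibromo-6-methylphenoxy)tri(propan-2-yl)silane | Cc1cc(Br)cc(Br)c1O[Si](C(C)C)(C(C)C)C(C)C | intermediate
3 | [2,4-dibromo-6-(bromomethyl)phenoxy]tri(propan-2-yl)silane | BrCc1cc(Br)cc(Br)c1O[Si](C(C)C)(C(C)C)C(C)C | intermediate
4 | 5-bromo-2-methylpent-2-ene | CC(C)=CCCBr | starting material
5 | (2E)-5-bromo-2-methylpent-2-enal | O=C/C(C)=C/CCBr | intermediate
6 | (2E)-5-bromo-1,1-dimethoxy-2-methylpent-2-ene | COC(OC)/C(C)=C/CCBr | intermediate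
7 | (2E)-3,7-dimethylocta-2,6-dienoic acid (geranic acid) | CC(C)=CCC/C(C)=C/C(=O)O | starting material
8 | (4S)-4-benzyl-1,3-oxazolidin-2-one | O=C1N[C@@H](Cc2ccccc2)CO1 | starting material
9 | (2E)-3,7-dimethylocta-2,6-dienoic pivalic anhydride (not isolated) | CC(C)=CCC/C(C)=C/C(=O)OC(=O)C(C)(C)C | intermediate
10 | (4S)-4-benzyl-3-[(2E)-3,7-dimethylocta-2,6-dienoyl]-1,3-oxazolidin-2-one | CC(C)=CCC/C(C)=C/C(=O)N1[C@@H](Cc2ccccc2)COC1=O | intermediate
11 | (4S)-4-benzyl-3-[(2S)-2-(ArCH2)-7-methyl-3-methylideneoct-6-enoyl]-1,3-oxazolidin-2-one | CC(C)=CCCC(=C)[C@H](Cc1cc(Br)cc(Br)c1O[Si](C(C)C)(C(C)C)C(C)C)C(=O)N1[C@@H](Cc2ccccc2)COC1=O | intermediate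
12 | (2S)-2-(ArCH2)-N-methoxy-N,7-dimethyl-3-methylideneoct-6-enamide | CC(C)=CCCC(=C)[C@H](Cc1cc(Br)cc(Br)c1O[Si](C(C)C)(C(C)C)C(C)C)C(=O)N(C)OC | intermediate
13 | [(3E)-5,5-dimethoxy-4-methylpent-3-en-1-yl]magnesium bromide (not isolated) | COC(OC)/C(C)=C/CC[Mg]Br | intermediate
14 | (7S,11E)-7-(ArCH2)-13,13-dimethoxy-2,12-dimethyl-6-methylidenetrideca-2,11-dien-8-one (not isolated) | CC(C)=CCCC(=C)[C@H](Cc1cc(Br)cc(Br)c1O[Si](C(C)C)(C(C)C)C(C)C)C(=O)CC/C=C(\C)C(OC)OC | intermediate
15 | (2E,7S)-7-(ArCH2)-2,12-dimethyl-8-methylidene-6-oxotrideca-2,11-dienal | CC(C)=CCCC(=C)[C@H](Cc1cc(Br)cc(Br)c1O[Si](C(C)C)(C(C)C)C(C)C)C(=O)CC/C=C(\C)C=O | intermediate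
16 | 11,12-epoxide of 15 (both epoxide epimers; not isolated) | CC1(C)OC1CCC(=C)[C@H](Cc2cc(Br)cc(Br)c2O[Si](C(C)C)(C(C)C)C(C)C)C(=O)CC/C=C(\C)C=O | intermediate
17 | (2E,7S)-7-(ArCH2)-2-methyl-8-methylidene-6-oxoundec-2-enedial | O=CCCC(=C)[C@H](Cc1cc(Br)cc(Br)c1O[Si](C(C)C)(C(C)C)C(C)C)C(=O)CC/C=C(\C)C=O | intermediate
18 | tertiary C10 radical formed from 17 by H-atom transfer (not isolated) | O=CCC[C](C)[C@H](Cc1cc(Br)cc(Br)c1O[Si](C(C)C)(C(C)C)C(C)C)C(=O)CC/C=C(\C)C=O | intermediate
19 | ring-B enolate (iron-bound, drawn as the free enolate; all three ring substituents equatorial, C10–CH3 axial; not isolated) | O=C1CC[C@H](C(C)=C[O-])[C@@](C)(CCC=O)[C@@H]1Cc1cc(Br)cc(Br)c1O[Si](C(C)C)(C(C)C)C(C)C | intermediate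
20 | (3R,4R,5S,9S,10R)-9-(ArCH2)-3-hydroxy-4,10-dimethyl-8-oxo-trans-decalin-4-carbaldehyde (3-OH equatorial, trans to CHO; 4-CH3 axial, cis to 10-CH3; 9-CH2Ar equatorial) | O=C1CC[C@@H]2[C@@](C)(C=O)[C@H](O)CC[C@@]2(C)[C@@H]1Cc1cc(Br)cc(Br)c1O[Si](C(C)C)(C(C)C)C(C)C | intermediate
21 | (3R,4R,5S,9S,10R)-9-(ArCH2)-3-hydroxy-4,10-dimethyl-4-(4-methylpenta-1,3-dienyl)-trans-decalin-8-one (E/Z mixture at C12=C13) | O=C1CC[C@@H]2[C@@](C)(C=CC=C(C)C)[C@H](O)CC[C@@]2(C)[C@@H]1Cc1cc(Br)cc(Br)c1O[Si](C(C)C)(C(C)C)C(C)C | intermediate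
22 | (3R,4R,5S,9S,10R)-9-(ArCH2)-3-hydroxy-4,10-dimethyl-4-(4-methylpent-3-enyl)-trans-decalin-8-one | O=C1CC[C@@H]2[C@@](C)(CCC=C(C)C)[C@H](O)CC[C@@]2(C)[C@@H]1Cc1cc(Br)cc(Br)c1O[Si](C(C)C)(C(C)C)C(C)C | intermediate
23 | (3R,4R,5S,9R,10S)-9-(ArCH2)-4,10-dimethyl-8-methylidene-4-(4-methylpent-3-enyl)-trans-decalin-3-ol (3-OH equatorial) | C=C1CC[C@@H]2[C@@](C)(CCC=C(C)C)[C@H](O)CC[C@@]2(C)[C@@H]1Cc1cc(Br)cc(Br)c1O[Si](C(C)C)(C(C)C)C(C)C | intermediate
24 | (4R,5S,9R,10S)-9-(ArCH2)-4,10-dimethyl-8-methylidene-4-(4-methylpent-3-enyl)-trans-decalin-3-one | C=C1CC[C@@H]2[C@@](C)(CCC=C(C)C)C(=O)CC[C@@]2(C)[C@@H]1Cc1cc(Br)cc(Br)c1O[Si](C(C)C)(C(C)C)C(C)C | intermediate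
25 | (3S,4R,5S,9R,10S)-9-(ArCH2)-4,10-dimethyl-8-methylidene-4-(4-methylpent-3-enyl)-trans-decalin-3-ol (3-OH axial) | C=C1CC[C@@H]2[C@@](C)(CCC=C(C)C)[C@@H](O)CC[C@@]2(C)[C@@H]1Cc1cc(Br)cc(Br)c1O[Si](C(C)C)(C(C)C)C(C)C | intermediate
26 | (3R,4R,5S,9R,10S)-9-(ArCH2)-3-bromo-4,10-dimethyl-8-methylidene-4-(4-methylpent-3-enyl)-trans-decalin (3-Br equatorial) | C=C1CC[C@@H]2[C@@](C)(CCC=C(C)C)[C@H](Br)CC[C@@]2(C)[C@@H]1Cc1cc(Br)cc(Br)c1O[Si](C(C)C)(C(C)C)C(C)C | intermediate
27 | (3R,4R,5S,9R,10S)-9-(ArCH2)-3-bromo-4-{2-[(2S)-3,3-dimethyloxiran-2-yl]ethyl}-4,10-dimethyl-8-methylidene-trans-decalin | C=C1CC[C@@H]2[C@@](C)(CC[C@@H]3OC3(C)C)[C@H](Br)CC[C@@]2(C)[C@@H]1Cc1cc(Br)cc(Br)c1O[Si](C(C)C)(C(C)C)C(C)C | intermediate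
28 | (3R,4R,5S,9R,10S)-9-(ArCH2)-3-bromo-4-[(3R)-3-bromo-4-hydroxy-4-methylpentyl]-4,10-dimethyl-8-methylidene-trans-decalin | C=C1CC[C@@H]2[C@@](C)(CC[C@@H](Br)C(C)(C)O)[C@H](Br)CC[C@@]2(C)[C@@H]1Cc1cc(Br)cc(Br)c1O[Si](C(C)C)(C(C)C)C(C)C | intermediate
29 | (3R,4R,5S,9R,10S)-9-(ArCH2)-3-bromo-4-[(3R)-3-bromo-4-chloro-4-methylpentyl]-4,10-dimethyl-8-methylidene-trans-decalin | C=C1CC[C@@H]2[C@@](C)(CC[C@@H](Br)C(C)(C)Cl)[C@H](Br)CC[C@@]2(C)[C@@H]1Cc1cc(Br)cc(Br)c1O[Si](C(C)C)(C(C)C)C(C)C | intermediate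
30 | 2,4-dibromo-6-{[(3R,4R,5S,9R,10S)-3-bromo-4-[(3R)-3-bromo-4-chloro-4-methylpentyl]-4,10-dimethyl-8-methylidene-trans-decalin-9-yl]methyl}phenol (CNP0318265.2) | C=C1CC[C@@H]2[C@@](C)(CC[C@@H](Br)C(C)(C)Cl)[C@H](Br)CC[C@@]2(C)[C@@H]1Cc1cc(Br)cc(Br)c1O | target

**Step count and risks**

Total step count: 20. Longest linear sequence: 17 steps (steps 1, 2 and 6–20, from 2,4-dibromo-6-methylphenol). The geranic acid branch (steps 5–20) runs over 16 steps, and the branch from 5-bromo-2-methylpent-2-ene (steps 3, 4 and 8–20) over 15 steps.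

Steps most likely to fail:

1. Step 10. Two processes threaten it. The first is loss of the C9 stereocentre around the cascade: the ketone is α-branched and β,γ-unsaturated, so it can enolise or move the alkene into conjugation, and the C10 radical is β to the carbonyl and could undergo a reversible 1,2-acyl shift. The second is weak discrimination of the two arms on the C10 radical, which would give the cis-fused epimer. The fallback answers the first process only: it takes C8 through the radical step at the alcohol oxidation level, so that there is neither an acidic C9–H nor a β-keto radical. It sets out from 14 (isolated after an NH4Cl quench of step 8) and comes back to the route at 24. Reduction of 14 with NaBH4 in MeOH at 0 °C would give the C8 alcohol F1 (either C8 epimer serves, since C8 returns to a ketone), and TBSCl/imidazole in DMF the silyl ether F2. Pyridinium p-toluenesulfonate in wet acetone would free the enal F3, and the conditions of step 9 would give, through the epoxide F4, the dialdehyde F5. The conditions of step 10 would then give the bicyclic hydroxy aldehyde F6, those of step 11 the diene F7 and those of step 12 the alkene F8. Camphorsulfonic acid (10 mol %) in MeOH would remove the alkyl silyl ether (the aryl silyl ether should survive) to give the diol F9, and Dess–Martin periodinane would oxidise both carbinols to the 3,8-dione F10. One equivalent of Ph3P=CH2 in THF at 0 °C would then methylenate the less hindered C8 carbonyl (the C3 carbonyl is flanked by the quaternary C4 and reacts far more slowly) to give 24.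

2. Step 16. E2 elimination to the C2=C3 alkene (the axial C2–H is antiperiplanar) and a 1,2-methyl shift from C4 can outrun SN2 at the neopentylic axial carbinol. The fallback separates activation from displacement, so that no basic phosphorus species is present when the leaving group departs: it sets out from 25 and comes back at 26. Tf2O/pyridine in CH2Cl2 at −30 °C would give the C3 trifluoromethanesulfonate F11, which would be displaced with inversion by the soluble, non-basic bromide Bu4NBr in toluene at 0 → 40 °C.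

3. Step 12. Diimide may not discriminate well enough between the hindered disubstituted C12=C13 alkene and the trisubstituted C14=C15 alkene of the conjugated diene (over-reduction, or no reaction). The fallback builds the chain so that the trisubstituted alkene is introduced only after the reduction: it sets out from 20 and comes back at 22. Wittig reaction of 20 with the ylide from (1,3-dioxolan-2-ylmethyl)triphenylphosphonium bromide and NaN(SiMe3)2 would give the alkenyl dioxolane F12. Diimide (as in step 12, now with a single C=C bond) would give the saturated dioxolane F13, and aqueous AcOH/THF at 50 °C the C14 aldehyde F14 (in equilibrium with its lactol on the C3–OH). Wittig reaction of F14 with isopropylidenetriphenylphosphorane (from isopropyltriphenylphosphonium iodide and NaN(SiMe3)2, −78 → 0 °C, at which the hindered C8 ketone should not react) would then give 22.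

Further compounds

F1 | step 10 | (7S,11E)-7-(ArCH2)-13,13-dimethoxy-2,12-dimethyl-6-methylidenetrideca-2,11-dien-8-ol (C8 epimers) | CC(C)=CCCC(=C)[C@H](Cc1cc(Br)cc(Br)c1O[Si](C(C)C)(C(C)C)C(C)C)C(O)CC/C=C(\C)C(OC)OC
F2 | step 10 | tert-butyldimethylsilyl ether of F1 | CC(C)=CCCC(=C)[C@H](Cc1cc(Br)cc(Br)c1O[Si](C(C)C)(C(C)C)C(C)C)C(O[Si](C)(C)C(C)(C)C)CC/C=C(\C)C(OC)OC
F3 | step 10 | (2E,7S)-7-(ArCH2)-6-(tert-butyldimethylsilyloxy)-2,12-dimethyl-8-methylidenetrideca-2,11-dienal | CC(C)=CCCC(=C)[C@H](Cc1cc(Br)cc(Br)c1O[Si](C(C)C)(C(C)C)C(C)C)C(O[Si](C)(C)C(C)(C)C)CC/C=C(\C)C=O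
F4 | step 10 | 11,12-epoxide of F3 (both epoxide epimers) | CC1(C)OC1CCC(=C)[C@H](Cc2cc(Br)cc(Br)c2O[Si](C(C)C)(C(C)C)C(C)C)C(O[Si](C)(C)C(C)(C)C)CC/C=C(\C)C=O
F5 | step 10 | (2E,7S)-7-(ArCH2)-6-(tert-butyldimethylsilyloxy)-2-methyl-8-methylideneundec-2-enedial | O=CCCC(=C)[C@H](Cc1cc(Br)cc(Br)c1O[Si](C(C)C)(C(C)C)C(C)C)C(O[Si](C)(C)C(C)(C)C)CC/C=C(\C)C=O
F6 | step 10 | 8-(tert-butyldimethylsilyloxy) analogue of 20 (C8 carbinol in place of the ketone; C8 epimers) | CC(C)(C)[Si](C)(C)OC1CC[C@@H]2[C@@](C)(C=O)[C@H](O)CC[C@@]2(C)[C@@H]1Cc1cc(Br)cc(Br)c1O[Si](C(C)C)(C(C)C)C(C)C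
F7 | step 10 | 8-(tert-butyldimethylsilyloxy) analogue of 21 | CC(C)(C)[Si](C)(C)OC1CC[C@@H]2[C@@](C)(C=CC=C(C)C)[C@H](O)CC[C@@]2(C)[C@@H]1Cc1cc(Br)cc(Br)c1O[Si](C(C)C)(C(C)C)C(C)C
F8 | step 10 | 8-(tert-butyldimethylsilyloxy) analogue of 22 | CC(C)(C)[Si](C)(C)OC1CC[C@@H]2[C@@](C)(CCC=C(C)C)[C@H](O)CC[C@@]2(C)[C@@H]1Cc1cc(Br)cc(Br)c1O[Si](C(C)C)(C(C)C)C(C)C
F9 | step 10 | 8-hydroxy analogue of 22 (3,8-diol; C8 epimers) | OC1CC[C@@H]2[C@@](C)(CCC=C(C)C)[C@H](O)CC[C@@]2(C)[C@@H]1Cc1cc(Br)cc(Br)c1O[Si](C(C)C)(C(C)C)C(C)C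
F10 | step 10 | (4R,5S,9S,10R)-9-(ArCH2)-4,10-dimethyl-4-(4-methylpent-3-enyl)-trans-decalin-3,8-dione | O=C1CC[C@@H]2[C@@](C)(CCC=C(C)C)C(=O)CC[C@@]2(C)[C@@H]1Cc1cc(Br)cc(Br)c1O[Si](C(C)C)(C(C)C)C(C)C
F11 | step 16 | C3 trifluoromethanesulfonate of 25 (axial) | C=C1CC[C@@H]2[C@@](C)(CCC=C(C)C)[C@@H](OS(=O)(=O)C(F)(F)F)CC[C@@]2(C)[C@@H]1Cc1cc(Br)cc(Br)c1O[Si](C(C)C)(C(C)C)C(C)C
F12 | step 12 | (3R,4R,5S,9S,10R)-9-(ArCH2)-4-[2-(1,3-dioxolan-2-yl)ethenyl]-3-hydroxy-4,10-dimethyl-trans-decalin-8-one | O=C1CC[C@@H]2[C@@](C)(C=CC3OCCO3)[C@H](O)CC[C@@]2(C)[C@@H]1Cc1cc(Br)cc(Br)c1O[Si](C(C)C)(C(C)C)C(C)C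
F13 | step 12 | (3R,4R,5S,9S,10R)-9-(ArCH2)-4-[2-(1,3-dioxolan-2-yl)ethyl]-3-hydroxy-4,10-dimethyl-trans-decalin-8-one | O=C1CC[C@@H]2[C@@](C)(CCC3OCCO3)[C@H](O)CC[C@@]2(C)[C@@H]1Cc1cc(Br)cc(Br)c1O[Si](C(C)C)(C(C)C)C(C)C
F14 | step 12 | 3-[(3R,4R,5S,9S,10R)-9-(ArCH2)-3-hydroxy-4,10-dimethyl-8-oxo-trans-decalin-4-yl]propanal | O=C1CC[C@@H]2[C@@](C)(CCC=O)[C@H](O)CC[C@@]2(C)[C@@H]1Cc1cc(Br)cc(Br)c1O[Si](C(C)C)(C(C)C)C(C)C
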